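The second chain carrier is the species I follow here: the chain step that takes substrate runs through it.

    initiator → 2 initiating radical (k1 = 0.0030 /s)
    substrate + initiating radical → capped initiator + first chain carrier (k2 = 81000 /M/s)
    partner + first chain carrier → target + second chain carrier (k3 = 4400 /M/s)
    substrate + second chain carrier → by-product + first chain carrier (k4 = 5600 /M/s)
    first chain carrier → ended carrier (k5 = 2.1 /s)
    2 second chain carrier → ended chains A (k6 = 9.1 × 10⁷ /M/s)
    2 first chain carrier → ended chains B (k7 = 1 × 10⁸ /M/s)
    target ⇌ isomer of the product (K8 = 2.7, k8 = 3.9 × 10⁻⁴ /s)

all flasks: substrate 0.093 M; initiator 0.93 mM; time 15 min
- south: partner 0.230 M
- south-west: partner 0.100 M
- west: partner 0.150 M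

- percentages count the substrate that a species holds: one ended chains B counts as two
- a step written with two of one species runs at k times the square of its concentration and takes two of it each time
- run time (south): 15 min

* which of these there is most of at the end, counted by the substrate in it, south (substrate / first chain carrier / target / isomer of the product)
* which of these there is most of at the end, counted by the substrate in it, south-west (substrate / first chain carrier / target / isomer of the product)
* which of these there is most of at the end, counted by the substrate in it, west (substrate / first chain carrier / target / isomer of the product)
* amount of the one of these that there is most of at the end, in percent of the substrate charged, south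
* amount of the one of these that there is most of at the end, in percent of the substrate charged, south-west
* amount of the one of these that there is most of at the end, in percent of the substrate charged, west

I carry one quantity, the chain dose: the integral over the run of the pseudo-first-order rate at which second chain carrier removes substrate. The fraction of substrate left is then exp(−dose).

1. Main step. Suppose initiator feeds the chain and carriers end by the pairing of second chain carrier. Making equals ending at a level of 1.75 × 10⁻⁷ M, which gives substrate a starting rate of 0.0588 /min.

2. Initiator decay. Its half-life of 3.9 min is shorter than the run of 15 min, so the carrier level falls with the root of the initiator. I replace that curve by its mean, 0.549 of the starting level. Then dose = 0.484 and 61.6% of the substrate is left in this reckoning, which holds no partner yet.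

3. Pairing of first chain carrier. The two chain steps run at equal rates, so first over second carrier is 5600 /M/s times substrate over 4400 /M/s times partner. I take mean substrate as 0.808 of its charge. In west, partner left is 1.42 per charged substrate, so the carrier ratio is 0.724. Adding this ending scales the dose by 0.797, leaving 68.0% in west. The same reckoning gives 64.5% in south and 73.6% in south-west.

4. Check of the mean. With starting fractions, west gives 68.9%. With the end fractions of step 2 it gives 66.9%. The mean therefore costs about a point.

5. The rest. Initiating radical takes 1.87% of the substrate, which pushes the figure down. In west, the first-order ending of first chain carrier starts at 3.80% of the initiation, which pushes it up. I let these offset and commit to the numbers of step 3, with substrate the largest in each flask.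

The forecast also names substrate in each flask, with 64.5% in south, 73.5% in south-west and 68.5% in west. Its grounds include that “more partner lowers the substrate left only modestly”. In west I hold 68.0% against its 68.5%.

The simulation gives substrate in each flask: 64.0% in south, 73.3% in south-west and 67.8% in west. Both reckonings stand within a point of these.

West has not come to rest at 15 min. Initiator stands at 6.7%, and the unspent share of the dose is 25.9%. Adding that share to the dose gives 59.4% of the substrate in west, while ten times the time gives 60.5%. Over the same span in west, target goes from 25.5% to 10.8% and isomer of the product from 5.92% to 27.9%.

The neighbour is west with 3.7 × 10⁻⁴ M of initiator. Its dose before step 3 is 0.305, mean substrate is 0.868, and the reckoning leaves 78.6%. The simulation gives 79.2%.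

The numbers are invented.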